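Remark: atoms are numbered C1–C9 as in the bicycle of the target (C1 beside CMe2 C8, C5 beside CH2 C6), also in the monocyclic precursors; geranyl = (2E)-3,7-dimethylocta-2,6-dien-1-yl, prenyl = 3-methylbut-2-en-1-yl, ArCO = 3,4-bis(tert-butyldimethylsilyloxy)benzoyl; enolised triketones are written as one tautomer, so 10 is named as the cyclohexa-2,4-dien-1-one that its SMILES encodes (a cyclohexa-2,5-dien-1-one name would describe another tautomer of the same substance), and CIP descriptors refer to the tautomer drawn.

## Structural features

The target is a type B polyprenylated acylphloroglucinol. Ring A (C1, C8, C7, C6, C5, C9) is a cyclohexanone and ring B (C1, C2, C3, C4, C5, C9) an enolised 2-acyl-1,3-diketone; the rings share the bridgeheads C1 and C5 and the ketone C9, and C3 carries the 3,4-dihydroxybenzoyl group. Both bridgeheads are quaternary and geranylated, C1 stands next to the quaternary gem-dimethyl carbon C8, and C8 next to the stereocentre C7 with its equatorial prenyl group. There are three stereocentres (1S,5S,7R); C1 and C5 are tied together by the bicycle, so only the absolute sense of the bicycle and the orientation at C7 are free. Five trisubstituted alkenes (acid-induced cyclisation), an acidic chelating triketone (O-alkylation, retro-Claisen cleavage) and an oxidisable catechol exclude strong acid, hydrogenation and late oxidants. The real difficulty is the C1–C8–C7 region inside a bridged ring, together with absolute control far from any functional handle. The key step uses the fact that C8 is a CMe2 carbon on C1, which lies between the C2 and C9 carbonyls: C8 is an isopropyl carbon of a dearomatised acylphloroglucinol at a higher oxidation level and is electrophilic as an isopropylidene, while C7 becomes the α-carbon of an aldehyde once the prenyl CH2 is traced back to a formyl group.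

## Logic of the disconnections

20 to 19: the two phenolic O–H bonds are traced back to O–Si bonds. The catechol must be masked through every oxidising and basic step, and fluoride is the one deprotection that spares five alkenes and the triketone. The skeleton is unchanged; the forward step needs buffered fluoride.

19 to 17 and 18: the C1–CH2 bond of the bridgehead geranyl group is cut. In 17 the C1–H is the only activated C–H besides the enol, and a bridgehead can only be substituted with retention. Ten carbons and one quaternary centre are removed, and 17 has exactly the C1–H that the key step leaves. The forward step must form a dianion and alkylate on carbon, not on oxygen.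

17 to 16 to 14: the prenyl C=C bond is cut, then the bond between the CH2 on C7 and the aldehyde carbon of 16. This turns the prenyl group into the formyl group that makes C7 an enamine carbon. The forward steps must tolerate the acidic enol, leave the C9 ketone alone and not scramble C7.

14 to 10: the C7–C8 bond is cut and two hydrogens are returned (to C8 and to oxygen). Ring A, the quaternary C8 and the stereocentres C1 and C7 disappear, leaving a monocyclic dearomatised acylphloroglucinol with one stereocentre. The forward step must oxidise only the isopropyl group and then close a hindered bond whose acceptor α-carbon becomes a bridgehead.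

10 to 8 and 9: the C5–C6 bond is cut. This returns an achiral, fully substituted aromatic ring and a three-carbon enal, so all absolute stereochemistry rests on one catalytic step. The forward step must attack the geranyl-bearing carbon (not the isopropyl- or aroyl-bearing carbon, not oxygen) with facial control.

8 to 7: the two O–Si bonds are cut. Silylation is placed here because after this point base, acrolein and an oxidant follow. The forward step must silylate the catechol in the presence of three ring hydroxyls.

7 to 5 and 6: the aryl C–CH2 bond of the geranyl group is cut; the position is the only free ring carbon of 5. The forward step must alkylate carbon with a free catechol present and without closing the chain onto a neighbouring hydroxyl.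

5 to 3 and 4: the aryl C–CH bond of the isopropyl group is cut. The forward step must stop after one alkylation at two equivalent positions.

3 to 1 and 2: the aryl–carbonyl bond is cut, giving two commercial phenols. The forward step is a single acylation that deactivates the ring against a second one.

## Other disconnections considered

Alternative 1: The cut is the C4–C5 bond of ring B together with a hydride at C6. It leads back to the ring A enone A2, a 2-geranylcyclohex-2-enone carrying on C1 a geranyl group and a methyl (E)-3-methoxyacrylate bound through its β-carbon, with the C8 methyls and the C7 prenyl group in place. Forward, K[(s-Bu)3BH] should add hydride to C6, and the regiodefined C5 potassium enolate should attack the ester of the axial acrylate in a Claisen (Dieckmann-type) closure to give the vinylogous ester A1.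
- In its favour: the ring-closing bond is made by a ring carbon that becomes sp3 as the bridgehead forms, so no strained enolate is involved; the enolate is generated at one site only; both geranyl groups and the C7/C8 array exist before the bicycle, so no late bridgehead alkylation is needed.
- Against it here: A2 is itself a demanding target (a quaternary C1 beside CMe2 and beside C7, with the acrylate axial), the hydride must choose C6 over the methoxyacrylate and over the C9 carbonyl, and after A1 a C3 aroylation, an O-demethylation and the desilylation remain; absolute configuration has to be built early in an aliphatic sequence.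
- Comparison: on structure A1 is ahead of 14 (all three side chains present). On mechanism it is the better plan, because each step is of a known type and stereoelectronically normal. On step economy it is worse: the aliphatic route to A2 is estimated at well over the five aromatic steps that lead to 10.

Alternative 2: The cut is the C1–C8 bond. The precursor is the symmetric dienone A4, 4-geranyl-3,5-dimethoxycyclohexa-2,5-dien-1-one carrying on C4 a 2-isopropenyl-5-methylhex-4-enyl (lavandulyl) chain whose only stereocentre is C7. Forward, Co(salen) (C16H14CoN2O2, divalent cobalt), PhSiH3 and N-fluoro-2,4,6-trimethylpyridinium triflate should transfer a hydrogen atom to the isopropenyl group; the C8 radical, oxidised to the cation, should be captured by one of the two enol ether carbons, and loss of methyl from the oxocarbenium ion should give A3.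
- In its favour: this is the polarity of the biosynthesis, the two most hindered carbons are joined intramolecularly, the bridgehead becomes sp3 in the bond-forming event, and one stereocentre chooses between the two enol ethers and so fixes C5 and C1.
- Against it here: three trisubstituted alkenes compete for hydrogen-atom transfer, the degree of selection between the enol ethers is uncertain, A4 requires alkylation with a β-branched, unreactive electrophile, and after A3 a bridgehead geranylation, a C3 aroylation, a demethylation and a desilylation remain.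
- Comparison: on structure A3 already has the C7 prenyl group (better than 14, which needs a homologation) but lacks the aroyl group (worse). On mechanism it matches known cation–enol closures and is the sounder plan at the key step; both plans let one stereocentre control the rest (equal). On step economy the two are estimated to be about equal, with more late-stage lithiations in this alternative.

Alternative 3: The cuts are C5–C6 and the bond from C7 to the prenyl CH2, in one operation. The precursor A6 is a dearomatised acylphloroglucinol with geranyl and 1,1-dimethylallyl on C1 and geranyl on the enol carbon C5. Forward, PdCl2(MeCN)2 (divalent palladium) should activate the vinyl group, C5 should attack C6 anti to the metal, and the C7–Pd bond should insert 3-chloro-3-methylbut-1-ene A7 and expel chloride, giving A5, which is identical with 19.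
- In its favour: it is the most convergent plan, redox-neutral in palladium, the product is one deprotection from the target, and the ring carbon becomes sp3 as the ring closes.
- Against it here: A6 needs an intermolecular, enantioselective reverse prenylation that creates the vicinal quaternary pair C1–C8; in the key step attack through the enol oxygen and 5-exo closure compete; four trisubstituted alkenes can bind the metal; β-hydride loss from C7–Pd (hydrogens on C6) should be faster than insertion of a hindered alkene; C7 is set kinetically and cannot be corrected.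
- Comparison: on step economy it is clearly better (A5 equals 19 without homologation or bridgehead alkylation). On structure it is better as well. On mechanism it has more competing channels than the chosen closure, and the chosen plan is better at C7, which it sets under thermodynamic control.

Key step: step 6

## Route

Step 1
Reactants: 1 phloroglucinol; 2 3,4-dihydroxybenzoic acid
Product: 3 (3,4-dihydroxyphenyl)(2,4,6-trihydroxyphenyl)methanone
Conditions: BF3·OEt2, 90 °C; then H2O
Reagents that add atoms: none
Why: Friedel–Crafts acylation of the most electron-rich arene by the BF3-activated acid; the ring of 2 is deactivated by its own carbonyl, and the first acyl group deactivates 1 against a second acylation.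

Step 2
Reactants: 3; 4 propan-2-ol
Product: 5 (3,4-dihydroxyphenyl)[2,4,6-trihydroxy-3-(propan-2-yl)phenyl]methanone
Conditions: 4 (1.0 equiv), MeSO3H, 50 °C
Reagents that add atoms: none
Why: Friedel–Crafts alkylation: the 2-propyl cation equivalent formed from 4 should attack one of the two equivalent free positions of the phloroglucinol ring, the catechol ring being deactivated by the ketone; 4 is the limiting reagent so that dialkylation stays minor and unchanged 3 can be recycled.

Step 3
Reactants: 5; 6 geraniol
Product: 7 (3,4-dihydroxyphenyl)[3-geranyl-2,4,6-trihydroxy-5-(propan-2-yl)phenyl]methanone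
Conditions: 6 (1.2 equiv), BF3·OEt2 (0.5 equiv), dioxane, 0 °C to rt
Reagents that add atoms: none
Why: Friedel–Crafts allylation: the BF3-activated allylic alcohol should be attacked through its primary terminus by the single free carbon of the phloroglucinol ring, which lies between two hydroxyl groups; the phenolic oxygens, the catechol included, do not compete under acid, and low temperature should preserve the E geometry and suppress closure of the chain onto a neighbouring hydroxyl.

Step 4
Reactants: 7
Product: 8 [3,4-bis(tert-butyldimethylsilyloxy)phenyl][3-geranyl-2,4,6-trihydroxy-5-(propan-2-yl)phenyl]methanone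
Conditions: TBSCl (2.2 equiv), imidazole, DMF, 0 °C
Reagents that add atoms: tert-butyldimethylsilyl chloride, CC(C)(C)[Si](C)(C)Cl
Why: Silylation under kinetic control: the two catechol hydroxyls are unhindered, whereas each phloroglucinol hydroxyl is flanked by two ring substituents and two of them are hydrogen-bonded to the ketone. The silyl ethers are needed because the oxidant of step 6 would otherwise convert the catechol into the quinone.

Step 5
Reactants: 8; 9 acrolein
Product: 10 (6S)-2-(ArCO)-6-geranyl-3,5-dihydroxy-6-(3-oxopropyl)-4-(propan-2-yl)cyclohexa-2,4-dien-1-one (in equilibrium with its cyclic hemiacetal; used without storage)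
Conditions: 9 (2 equiv), O-allyl-N-(9-anthracenylmethyl)cinchonidinium or -cinchoninium bromide (10 mol%), K2CO3 (0.5 equiv, solid), PhMe, −40 °C; AcOH quench
Reagents that add atoms: none
Why: Phase-transfer-catalysed asymmetric Michael addition with dearomatisation, the reaction type used for enantioselective alkylative dearomatisation of acylphloroglucinols with enals: the chiral ammonium phenoxide should add through the geranyl-bearing carbon, which is less hindered than the isopropyl-bearing carbon and more electron-rich than the aroyl-bearing one. The quaternary stereocentre C5 is set by the face of the ion pair that the catalyst leaves open; of the two pseudoenantiomers, the one that delivers 6S is chosen. Solid carbonate at low temperature is used so that the aryl silyl ethers are not cleaved.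

Step 6
Reactants: 10
Product: 14 (1S,5S,7R)-3-(ArCO)-7-formyl-5-geranyl-4-hydroxy-8,8-dimethylbicyclo[3.3.1]non-3-ene-2,9-dione, via isopropylidene trione 11 (not isolated), via side-chain pyrrolidine enamine 12 (not isolated), via bicyclic enamine 13 (not isolated)
Conditions: Ag2O (1.2 equiv), 2,2,6,6-tetramethylpiperidin-1-oxyl (0.3 equiv), 4 Å MS, PhMe, 0 °C to rt; filtration through Celite; then pyrrolidine (1.2 equiv), AcOH (2 equiv), PhMe (0.01 M), rt to 50 °C; aq. NH4Cl
Reagents that add atoms: water, O
Why: Proposed new method: Ag2O with the nitroxyl should remove the enolic hydrogen and the tertiary C8–H of the isopropyl group on C1 (enol radical, capture at C1 by the nitroxyl, loss of the hydroxylamine, which silver oxide re-oxidises), giving the cross-conjugated isopropylidene trione 11, which cannot aromatise because C5 is quaternary; once the silver is filtered off, buffered pyrrolidine converts the aldehyde (free or as its lactol) into enamine 12. The enamine carbon C7 then adds to C8 of the C1=C8 acceptor, the charge is taken up by the C2 carbonyl as a strained bridgehead enolate that is protonated on C1 by acetic acid as the bond forms, and the iminium ion relaxes to enamine 13, which is hydrolysed to 14 on work-up. The closest known reaction types are the silver oxide/nitroxyl dehydrogenation of alkylated dearomatised acylphloroglucinols to alkylidene triones and amine-mediated intramolecular enamine Michael additions to alkylidene 1,3-dicarbonyl compounds; their union on a ring-bound isopropylidene, with a bridgehead created at the acceptor α-carbon, is without direct precedent. Ring A closes in a 6-endo-trig mode with respect to the acceptor (both C8 and C1 lie in the new ring), through a chair-like arrangement in which the axial C5–C6 bond carries the enamine over C8. C1 is not an independent stereocentre, since with C5 fixed the bicycle can only form with the C1–C8 bond axial on ring B and the new C1–H equatorial; C7 is set under thermodynamic control, because it remains epimerisable through 13 and its iminium ion, and should settle with the formyl group equatorial (anti to ring B), which is the 7R configuration required. The step needs site-selective dehydrogenation, secured because the isopropyl methine is the only C–H on a carbon bound to an enol carbon, and it needs the C7–C8 closure to win over lactol formation, aza-Michael addition of pyrrolidine at C8, Mannich closure at C3 and tautomerisation to the isopropenyl enol; all of these are reversible under the buffered conditions, whereas the closure ends in a bridgehead C–H that an amine cannot remove again.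

Step 7
Reactants: 14
Product: 16 (1S,5S,7S)-3-(ArCO)-5-geranyl-4-hydroxy-8,8-dimethyl-7-(2-oxoethyl)bicyclo[3.3.1]non-3-ene-2,9-dione, via methyl enol ether 15 (not isolated)
Conditions: Ph3P(CH2OMe)Cl (4.5 equiv), KN(SiMe3)2 (4.3 equiv), THF, 0 °C; 14, 0 °C to rt; then 2 M aq. HCl, THF, rt
Reagents that add atoms: (methoxymethyl)triphenylphosphonium chloride, COC[P+](c1ccccc1)(c1ccccc1)c1ccccc1.[Cl-]; water, O
Why: Wittig methoxymethylenation followed by enol ether hydrolysis (one-carbon homologation): the first equivalent of base turns the triketone into its enolate, which shields C2, C4 and the aroyl carbonyl, and the C9 ketone between two bridgeheads is too hindered to react; dilute acid hydrolyses only the enol ether. After olefination C7 is no longer epimerisable, and any epimerisation of 14 before it returns the favoured equatorial isomer (the descriptor changes to 7S only through CIP priorities).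

Step 8
Reactants: 16
Product: 17 (1S,5S,7R)-3-(ArCO)-5-geranyl-4-hydroxy-8,8-dimethyl-7-prenylbicyclo[3.3.1]non-3-ene-2,9-dione
Conditions: Ph3P(i-Pr)I (4 equiv), n-BuLi (3.8 equiv), THF, 0 °C; 16, −78 °C to rt
Reagents that add atoms: isopropyltriphenylphosphonium iodide, CC(C)[P+](c1ccccc1)(c1ccccc1)c1ccccc1.[I-]
Why: Wittig reaction with the isopropylidene ylide converts the aldehyde into the trisubstituted alkene of the prenyl group; the ylide carbon is symmetrical, so no alkene geometry arises, and the triketonate again protects ring B.

Step 9
Reactants: 17; 18 geranyl bromide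
Product: 19 (1S,5S,7R)-3-(ArCO)-1,5-digeranyl-4-hydroxy-8,8-dimethyl-7-prenylbicyclo[3.3.1]non-3-ene-2,9-dione
Conditions: LiN(i-Pr)2 (3.2 equiv), THF, −78 to −20 °C; 18 (1.3 equiv), −78 to 0 °C
Reagents that add atoms: none
Why: Alkylation of a β-dicarbonyl dianion at its more basic carbon, combined with bridgehead lithiation as used on bicyclic triones of this family: the first equivalent of base gives the triketonate, further base removes the only remaining activated C–H, the bridgehead C1–H between the C2 and C9 carbonyls, and the lithiated carbon rather than the delocalised oxygens should attack the allylic bromide. The quaternary stereocentre C1 can only form with retention, because the bicycle exposes a single exo position.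

Step 10
Reactants: 19
Product: 20 (1S,5S,7R)-3-(3,4-dihydroxybenzoyl)-1,5-digeranyl-4-hydroxy-8,8-dimethyl-7-prenylbicyclo[3.3.1]non-3-ene-2,9-dione (CNP0178719.1)
Conditions: Bu4NF (3 equiv), AcOH (3 equiv), THF, 0 °C
Reagents that add atoms: none
Why: Fluoride cleavage of the two aryl silyl ethers; acetic acid buffers the fluoride so that catecholate and triketonate are not exposed to base and air, and the alkenes and stereocentres are untouched.

## Compound list

1 | benzene-1,3,5-triol (phloroglucinol) | Oc1cc(O)cc(O)c1 | starting material
2 | 3,4-dihydroxybenzoic acid | O=C(O)c1ccc(O)c(O)c1 | starting material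
3 | (3,4-dihydroxyphenyl)(2,4,6-trihydroxyphenyl)methanone | O=C(c1ccc(O)c(O)c1)c1c(O)cc(O)cc1O | intermediate
4 | propan-2-ol | CC(C)O | starting material
5 | (3,4-dihydroxyphenyl)[2,4,6-trihydroxy-3-(propan-2-yl)phenyl]methanone | CC(C)c1c(O)cc(O)c(C(=O)c2ccc(O)c(O)c2)c1O | intermediate
6 | geraniol, (2E)-3,7-dimethylocta-2,6-dien-1-ol | CC(C)=CCC/C(C)=C/CO | starting material
7 | (3,4-dihydroxyphenyl){3-[(2E)-3,7-dimethylocta-2,6-dien-1-yl]-2,4,6-trihydroxy-5-(propan-2-yl)phenyl}methanone | CC(C)=CCC/C(C)=C/Cc1c(O)c(C(C)C)c(O)c(C(=O)c2ccc(O)c(O)c2)c1O | intermediate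
8 | [3,4-bis(tert-butyldimethylsilyloxy)phenyl]{3-[(2E)-3,7-dimethylocta-2,6-dien-1-yl]-2,4,6-trihydroxy-5-(propan-2-yl)phenyl}methanone | CC(C)=CCC/C(C)=C/Cc1c(O)c(C(C)C)c(O)c(C(=O)c2ccc(O[Si](C)(C)C(C)(C)C)c(O[Si](C)(C)C(C)(C)C)c2)c1O | intermediate
9 | prop-2-enal (acrolein) | C=CC=O | starting material
10 | (6S)-2-[3,4-bis(tert-butyldimethylsilyloxy)benzoyl]-6-[(2E)-3,7-dimethylocta-2,6-dien-1-yl]-3,5-dihydroxy-6-(3-oxopropyl)-4-(propan-2-yl)cyclohexa-2,4-dien-1-one | CC(C)=CCC/C(C)=C/C[C@]1(CCC=O)C(=O)C(C(=O)c2ccc(O[Si](C)(C)C(C)(C)C)c(O[Si](C)(C)C(C)(C)C)c2)=C(O)C(C(C)C)=C1O | intermediate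
11 | (6S)-2-[3,4-bis(tert-butyldimethylsilyloxy)benzoyl]-6-[(2E)-3,7-dimethylocta-2,6-dien-1-yl]-3-hydroxy-6-(3-oxopropyl)-4-(propan-2-ylidene)cyclohex-2-ene-1,5-dione | CC(C)=CCC/C(C)=C/C[C@]1(CCC=O)C(=O)C(C(=O)c2ccc(O[Si](C)(C)C(C)(C)C)c(O[Si](C)(C)C(C)(C)C)c2)=C(O)C(=C(C)C)C1=O | intermediate (not isolated)
12 | (6R)-2-[3,4-bis(tert-butyldimethylsilyloxy)benzoyl]-6-[(2E)-3,7-dimethylocta-2,6-dien-1-yl]-3-hydroxy-4-(propan-2-ylidene)-6-[(2E)-3-(pyrrolidin-1-yl)prop-2-en-1-yl]cyclohex-2-ene-1,5-dione (same spatial arrangement at the quaternary carbon as 10) | CC(C)=CCC/C(C)=C/C[C@]1(C/C=C/N2CCCC2)C(=O)C(C(=O)c3ccc(O[Si](C)(C)C(C)(C)C)c(O[Si](C)(C)C(C)(C)C)c3)=C(O)C(=C(C)C)C1=O | intermediate (not isolated)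
13 | (1S,5S,7E)-3-[3,4-bis(tert-butyldimethylsilyloxy)benzoyl]-5-[(2E)-3,7-dimethylocta-2,6-dien-1-yl]-4-hydroxy-8,8-dimethyl-7-(pyrrolidin-1-ylmethylidene)bicyclo[3.3.1]non-3-ene-2,9-dione | CC(C)=CCC/C(C)=C/C[C@]12C/C(=C\N3CCCC3)C(C)(C)[C@H](C(=O)C(C(=O)c4ccc(O[Si](C)(C)C(C)(C)C)c(O[Si](C)(C)C(C)(C)C)c4)=C1O)C2=O | intermediate (not isolated)
14 | (1S,5S,7R)-3-[3,4-bis(tert-butyldimethylsilyloxy)benzoyl]-5-[(2E)-3,7-dimethylocta-2,6-dien-1-yl]-7-formyl-4-hydroxy-8,8-dimethylbicyclo[3.3.1]non-3-ene-2,9-dione (formyl equatorial) | CC(C)=CCC/C(C)=C/C[C@]12C[C@@H](C=O)C(C)(C)[C@H](C(=O)C(C(=O)c3ccc(O[Si](C)(C)C(C)(C)C)c(O[Si](C)(C)C(C)(C)C)c3)=C1O)C2=O | intermediate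
15 | (1S,5S,7S)-3-[3,4-bis(tert-butyldimethylsilyloxy)benzoyl]-5-[(2E)-3,7-dimethylocta-2,6-dien-1-yl]-4-hydroxy-7-(2-methoxyethenyl)-8,8-dimethylbicyclo[3.3.1]non-3-ene-2,9-dione (E/Z mixture at the enol ether, both isomers converge) | CC(C)=CCC/C(C)=C/C[C@]12C[C@@H](C=COC)C(C)(C)[C@H](C(=O)C(C(=O)c3ccc(O[Si](C)(C)C(C)(C)C)c(O[Si](C)(C)C(C)(C)C)c3)=C1O)C2=O | intermediate (not isolated)
16 | (1S,5S,7S)-3-[3,4-bis(tert-butyldimethylsilyloxy)benzoyl]-5-[(2E)-3,7-dimethylocta-2,6-dien-1-yl]-4-hydroxy-8,8-dimethyl-7-(2-oxoethyl)bicyclo[3.3.1]non-3-ene-2,9-dione | CC(C)=CCC/C(C)=C/C[C@]12C[C@@H](CC=O)C(C)(C)[C@H](C(=O)C(C(=O)c3ccc(O[Si](C)(C)C(C)(C)C)c(O[Si](C)(C)C(C)(C)C)c3)=C1O)C2=O | intermediate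
17 | (1S,5S,7R)-3-[3,4-bis(tert-butyldimethylsilyloxy)benzoyl]-5-[(2E)-3,7-dimethylocta-2,6-dien-1-yl]-4-hydroxy-8,8-dimethyl-7-(3-methylbut-2-en-1-yl)bicyclo[3.3.1]non-3-ene-2,9-dione | CC(C)=CCC/C(C)=C/C[C@]12C[C@@H](CC=C(C)C)C(C)(C)[C@H](C(=O)C(C(=O)c3ccc(O[Si](C)(C)C(C)(C)C)c(O[Si](C)(C)C(C)(C)C)c3)=C1O)C2=O | intermediate
18 | geranyl bromide, (2E)-1-bromo-3,7-dimethylocta-2,6-diene | CC(C)=CCC/C(C)=C/CBr | starting material
19 | (1S,5S,7R)-3-[3,4-bis(tert-butyldimethylsilyloxy)benzoyl]-1,5-bis[(2E)-3,7-dimethylocta-2,6-dien-1-yl]-4-hydroxy-8,8-dimethyl-7-(3-methylbut-2-en-1-yl)bicyclo[3.3.1]non-3-ene-2,9-dione | CC(C)=CCC/C(C)=C/C[C@]12C[C@@H](CC=C(C)C)C(C)(C)[C@](C/C=C(\C)CCC=C(C)C)(C(=O)C(C(=O)c3ccc(O[Si](C)(C)C(C)(C)C)c(O[Si](C)(C)C(C)(C)C)c3)=C1O)C2=O | intermediate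
20 | (1S,5S,7R)-3-(3,4-dihydroxybenzoyl)-1,5-bis[(2E)-3,7-dimethylocta-2,6-dien-1-yl]-4-hydroxy-8,8-dimethyl-7-(3-methylbut-2-en-1-yl)bicyclo[3.3.1]non-3-ene-2,9-dione (CNP0178719.1) | CC(C)=CCC/C(C)=C/C[C@]12C[C@@H](CC=C(C)C)C(C)(C)[C@](C/C=C(\C)CCC=C(C)C)(C(=O)C(C(=O)c3ccc(O)c(O)c3)=C1O)C2=O | target

## Step count and least certain steps

Total: 10 steps. Longest linear sequence: 10 steps (from 1 to 20).

Step 6 (key step). Most likely failure: the ring closure stalls, because the conjugate addition must deliver its electron pair to C1 while the bicycle forms, that is into a bridgehead enolate that only the C2 carbonyl can stabilise, and only with strain. Meanwhile the isopropylidene trione can drain away by tautomerisation to the isopropenyl enol or by intermolecular hetero-Diels–Alder reaction with an alkene or enamine of a second molecule, and the aldehyde or its lactol can be over-oxidised during the silver stage.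

Fallback (known chemistry, sets out from 3, returns at 19): twofold Friedel–Crafts geranylation of 3 with 6 as in step 3 would give the 3,5-digeranyl pentaphenol F1, and silylation as in step 4 its catechol bis-silyl ether F2. Alkylative dearomatisation–annulation of F2 with the separately prepared enal 2-(2-acetoxypropan-2-yl)prop-2-enal F3, under the phase-transfer conditions of step 5, is the established way to close ring A in this family. One geranylated ring carbon adds to the enal CH2, acetate is lost, and the second geranylated ring carbon adds to the resulting β,β-dimethyl enal. The bridgehead therefore becomes sp3 in the ring-closing event and no bridgehead enolate is needed. With the catalyst of the appropriate handedness, this should give the 1,5-digeranyl-7-formyl bicycle F4. The sequence of step 7, through the methyl enol ether F5 to the homologous aldehyde F6, and the Wittig reaction of step 8 then lead to 19. Step 9 is not needed on this path.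

Step 9. Most likely failure: incomplete removal of the bridgehead proton from a substrate that is already an anion, and alkylation of the triketonate on oxygen by the excess of allylic bromide.

Fallback (sets out from 17, returns at 19): O-methylation with Me3SiCHN2 would give the regioisomeric methyl enol ethers, of which the 4-methoxy isomer F7 (C2 still a ketone beside C1) is carried on. A single bridgehead lithiation with LiN(i-Pr)2 and alkylation with 18, the form in which bridgehead substitution of such vinylogous esters is established, would give the C1-geranylated methyl ether F8. LiCl in DMSO at 120 °C would then cleave the methyl ether by SN2 attack at methyl and return 19; partial loss of a silyl group there is harmless because step 10 follows.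

Step 5. Most likely failure: poor facial selectivity at a fully substituted carbon, partial attack at the isopropyl-bearing carbon, loss of an aryl silyl ether to the base, and polymerisation of acrolein.

Fallback (sets out from 8, returns at 10): allylic alkylation with dearomatisation of the Tsuji–Trost type, catalysed by zerovalent palladium (Pd2(dba)3, (R,R)- or (S,S)-N,N′-cyclohexane-1,2-diylbis[2-(diphenylphosphanyl)benzamide], allyl methyl carbonate), would give the 6-allyl dienone F9. Hydroboration of the monosubstituted alkene with 9-borabicyclo[3.3.1]nonane and NaBO3 oxidation would give the primary alcohol F10, and oxidation with SO3·pyridine/DMSO would return 10.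

Step 2. Most likely failure: over-alkylation at the second equivalent ring position and some alkylation of the catechol ring, giving mixtures that are hard to separate.

Fallback (sets out from 1, returns at 5): exhaustive O-methylation (Me2SO4, K2CO3) would give 1,3,5-trimethoxybenzene F11. Ring lithiation (n-BuLi) and addition to acetone would give 2-(2,4,6-trimethoxyphenyl)propan-2-ol F12, and ionic hydrogenation (Et3SiH, CF3CO2H) 1,3,5-trimethoxy-2-(propan-2-yl)benzene F13. BBr3 demethylation would give 2-(propan-2-yl)benzene-1,3,5-triol F14, and acylation with 2 under the conditions of step 1 returns 5. Only one alkyl group can enter by this path.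

Step 3. Most likely failure: acid-induced closure of the geranyl chain onto a flanking hydroxyl and low conversion of the acyl-deactivated ring.

Fallback (sets out from 5, returns at 7): C-alkylation of the phloroglucinolate with 18 in cold aqueous KOH containing Na2B4O7, which holds the catechol as its cyclic borate so that the ring carbon is the only soft nucleophile. No new compound is made.

## Further compounds

F1 | step 6 | (3,4-dihydroxyphenyl){3,5-bis[(2E)-3,7-dimethylocta-2,6-dien-1-yl]-2,4,6-trihydroxyphenyl}methanone | CC(C)=CCC/C(C)=C/Cc1c(O)c(C/C=C(\C)CCC=C(C)C)c(O)c(C(=O)c2ccc(O)c(O)c2)c1O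
F2 | step 6 | [3,4-bis(tert-butyldimethylsilyloxy)phenyl]{3,5-bis[(2E)-3,7-dimethylocta-2,6-dien-1-yl]-2,4,6-trihydroxyphenyl}methanone | CC(C)=CCC/C(C)=C/Cc1c(O)c(C/C=C(\C)CCC=C(C)C)c(O)c(C(=O)c2ccc(O[Si](C)(C)C(C)(C)C)c(O[Si](C)(C)C(C)(C)C)c2)c1O
F3 | step 6 | 2-(2-acetoxypropan-2-yl)prop-2-enal | C=C(C=O)C(C)(C)OC(C)=O
F4 | step 6 | (1S,5S,7R)-3-[3,4-bis(tert-butyldimethylsilyloxy)benzoyl]-1,5-bis[(2E)-3,7-dimethylocta-2,6-dien-1-yl]-7-formyl-4-hydroxy-8,8-dimethylbicyclo[3.3.1]non-3-ene-2,9-dione | CC(C)=CCC/C(C)=C/C[C@]12C[C@@H](C=O)C(C)(C)[C@](C/C=C(\C)CCC=C(C)C)(C(=O)C(C(=O)c3ccc(O[Si](C)(C)C(C)(C)C)c(O[Si](C)(C)C(C)(C)C)c3)=C1O)C2=O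
F5 | step 6 | (1S,5S,7S)-3-[3,4-bis(tert-butyldimethylsilyloxy)benzoyl]-1,5-bis[(2E)-3,7-dimethylocta-2,6-dien-1-yl]-4-hydroxy-7-(2-methoxyethenyl)-8,8-dimethylbicyclo[3.3.1]non-3-ene-2,9-dione (E/Z mixture at the enol ether) | CC(C)=CCC/C(C)=C/C[C@]12C[C@@H](C=COC)C(C)(C)[C@](C/C=C(\C)CCC=C(C)C)(C(=O)C(C(=O)c3ccc(O[Si](C)(C)C(C)(C)C)c(O[Si](C)(C)C(C)(C)C)c3)=C1O)C2=O
F6 | step 6 | (1S,5S,7S)-3-[3,4-bis(tert-butyldimethylsilyloxy)benzoyl]-1,5-bis[(2E)-3,7-dimethylocta-2,6-dien-1-yl]-4-hydroxy-8,8-dimethyl-7-(2-oxoethyl)bicyclo[3.3.1]non-3-ene-2,9-dione | CC(C)=CCC/C(C)=C/C[C@]12C[C@@H](CC=O)C(C)(C)[C@](C/C=C(\C)CCC=C(C)C)(C(=O)C(C(=O)c3ccc(O[Si](C)(C)C(C)(C)C)c(O[Si](C)(C)C(C)(C)C)c3)=C1O)C2=O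
F7 | step 9 | (1S,5S,7R)-3-[3,4-bis(tert-butyldimethylsilyloxy)benzoyl]-5-[(2E)-3,7-dimethylocta-2,6-dien-1-yl]-4-methoxy-8,8-dimethyl-7-(3-methylbut-2-en-1-yl)bicyclo[3.3.1]non-3-ene-2,9-dione | CC(C)=CCC/C(C)=C/C[C@]12C[C@@H](CC=C(C)C)C(C)(C)[C@H](C(=O)C(C(=O)c3ccc(O[Si](C)(C)C(C)(C)C)c(O[Si](C)(C)C(C)(C)C)c3)=C1OC)C2=O
F8 | step 9 | (1S,5S,7R)-3-[3,4-bis(tert-butyldimethylsilyloxy)benzoyl]-1,5-bis[(2E)-3,7-dimethylocta-2,6-dien-1-yl]-4-methoxy-8,8-dimethyl-7-(3-methylbut-2-en-1-yl)bicyclo[3.3.1]non-3-ene-2,9-dione | CC(C)=CCC/C(C)=C/C[C@]12C[C@@H](CC=C(C)C)C(C)(C)[C@](C/C=C(\C)CCC=C(C)C)(C(=O)C(C(=O)c3ccc(O[Si](C)(C)C(C)(C)C)c(O[Si](C)(C)C(C)(C)C)c3)=C1OC)C2=O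
F9 | step 5 | (6S)-2-[3,4-bis(tert-butyldimethylsilyloxy)benzoyl]-6-[(2E)-3,7-dimethylocta-2,6-dien-1-yl]-3,5-dihydroxy-4-(propan-2-yl)-6-(prop-2-en-1-yl)cyclohexa-2,4-dien-1-one | CC(C)=CCC/C(C)=C/C[C@]1(CC=C)C(=O)C(C(=O)c2ccc(O[Si](C)(C)C(C)(C)C)c(O[Si](C)(C)C(C)(C)C)c2)=C(O)C(C(C)C)=C1O
F10 | step 5 | (6S)-2-[3,4-bis(tert-butyldimethylsilyloxy)benzoyl]-6-[(2E)-3,7-dimethylocta-2,6-dien-1-yl]-3,5-dihydroxy-6-(3-hydroxypropyl)-4-(propan-2-yl)cyclohexa-2,4-dien-1-one | CC(C)=CCC/C(C)=C/C[C@]1(CCCO)C(=O)C(C(=O)c2ccc(O[Si](C)(C)C(C)(C)C)c(O[Si](C)(C)C(C)(C)C)c2)=C(O)C(C(C)C)=C1O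
F11 | step 2 | 1,3,5-trimethoxybenzene | COc1cc(OC)cc(OC)c1
F12 | step 2 | 2-(2,4,6-trimethoxyphenyl)propan-2-ol | COc1cc(OC)c(C(C)(C)O)c(OC)c1
F13 | step 2 | 1,3,5-trimethoxy-2-(propan-2-yl)benzene | COc1cc(OC)c(C(C)C)c(OC)c1
F14 | step 2 | 2-(propan-2-yl)benzene-1,3,5-triol | CC(C)c1c(O)cc(O)cc1O
F0 | step 3 | none | none
A1 | alternative 1 | 1,5-digeranyl-2-methoxy-8,8-dimethyl-7-prenylbicyclo[3.3.1]non-2-ene-4,9-dione (configured as in 20) | CC(C)=CCC/C(C)=C/C[C@]12C[C@@H](CC=C(C)C)C(C)(C)[C@](C/C=C(\C)CCC=C(C)C)(C(OC)=CC1=O)C2=O
A2 | alternative 1 | methyl (2E)-3-[1,3-digeranyl-6,6-dimethyl-2-oxo-5-prenylcyclohex-3-en-1-yl]-3-methoxyprop-2-enoate (ring stereocentres as in A1) | CC(C)=CCC/C(C)=C/CC1=C[C@@H](CC=C(C)C)C(C)(C)[C@](C/C=C(\C)CCC=C(C)C)(/C(OC)=C\C(=O)OC)C1=O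
A3 | alternative 2 | 5-geranyl-4-methoxy-8,8-dimethyl-7-prenylbicyclo[3.3.1]non-3-ene-2,9-dione (C1–H, configured as in 17) | CC(C)=CCC/C(C)=C/C[C@]12C[C@@H](CC=C(C)C)C(C)(C)[C@H](C(=O)C=C1OC)C2=O
A4 | alternative 2 | 4-geranyl-3,5-dimethoxy-4-[(2R)-5-methyl-2-(prop-1-en-2-yl)hex-4-en-1-yl]cyclohexa-2,5-dien-1-one | CC(C)=CCC/C(C)=C/CC1(C[C@@H](CC=C(C)C)C(C)=C)C(OC)=CC(=O)C=C1OC
A5 | alternative 3 | bis(tert-butyldimethylsilyl) ether of the target (identical with 19) | CC(C)=CCC/C(C)=C/C[C@]12C[C@@H](CC=C(C)C)C(C)(C)[C@](C/C=C(\C)CCC=C(C)C)(C(=O)C(C(=O)c3ccc(O[Si](C)(C)C(C)(C)C)c(O[Si](C)(C)C(C)(C)C)c3)=C1O)C2=O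
A6 | alternative 3 | 2-[3,4-bis(tert-butyldimethylsilyloxy)benzoyl]-4,6-digeranyl-3,5-dihydroxy-6-(2-methylbut-3-en-2-yl)cyclohexa-2,4-dien-1-one (quaternary carbon configured as C1 of 19) | C=CC(C)(C)[C@]1(C/C=C(\C)CCC=C(C)C)C(=O)C(C(=O)c2ccc(O[Si](C)(C)C(C)(C)C)c(O[Si](C)(C)C(C)(C)C)c2)=C(O)C(C/C=C(\C)CCC=C(C)C)=C1O
A7 | alternative 3 | 3-chloro-3-methylbut-1-ene | C=CC(C)(C)Cl
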